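The dihydropyran ring (O1–C2–C3–C4–C4a–C8a) is cut at C3–C4 and O1–C2, giving an ortho-quinone methide and a two-carbon alkene. The route exploits the fact that C4, the methine carrying both arenes, sits on a ring carbon (C4a) flanked by two equivalent oxygens (future O1 and 5-OH): a simple triol carbinol ionises to a single o-quinone methide whichever oxygen reacts. In one operation a chiral phosphoric acid generates this species from the open diaryl carbinol and steers its [4+2] cycloaddition with phenyl vinyl sulfide, closing the pyran ring and fixing C4. The sulfur at C2 is then exchanged for methyl, trans to C4.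

Key step: step 3

Remark: the sense of induction of the (R)-configured phosphoric acid at C4 is assigned by analogy with related o-quinone methide cycloadditions; should it prove opposite, the (S)-catalyst is used and nothing else changes.
Remark: 1,8-dimethoxynaphthalene, 2,6-dihydroxybenzaldehyde and phenyl vinyl sulfide are taken as commercial starting materials.

Step 1
Reactants: 1 1,8-dimethoxynaphthalene
Product: 2 4-bromo-1,8-dimethoxynaphthalene
Conditions: NBS (1.0 equiv), MeCN, 0 °C → rt
Reagents that add atoms: N-bromosuccinimide, O=C1CCC(=O)N1Br
Why: Electrophilic aromatic bromination, which should occur para to one methoxy group (C4), the most activated and least hindered position of the symmetrical naphthalene, and stop at the monobromide with one equivalent of NBS.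

Step 2
Reactants: 2 4-bromo-1,8-dimethoxynaphthalene; 3 2,6-dihydroxybenzaldehyde
Product: 6 rac-2-[(4,5-dimethoxynaphthalen-1-yl)(hydroxy)methyl]benzene-1,3-diol, via aryllithium 4 (not isolated), via disodium diolate 5 (not isolated)
Conditions: 2 (1.2 equiv), n-BuLi, THF, −78 °C; separately 3, NaH (2.1 equiv), THF, 0 °C; combine, −78 → 0 °C; sat. aq NH4Cl, 0 °C; used without chromatography on acidic silica
Reagents that add atoms: none
Why: Bromine–lithium exchange followed by 1,2-addition of the aryllithium to the aldehyde, whose phenols are first converted into sodium phenoxides by a sacrificial base so that the aryl nucleophile is not consumed, should give the carbinol, whose racemic centre is erased in step 3.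

Step 3
Reactants: 6 rac-2-[(4,5-dimethoxynaphthalen-1-yl)(hydroxy)methyl]benzene-1,3-diol; 7 phenyl vinyl sulfide
Product: 9 (2S,4S)-4-(4,5-dimethoxynaphthalen-1-yl)-2-(phenylsulfanyl)-3,4-dihydro-2H-1-benzopyran-5-ol, via o-quinone methide 8 (not isolated)
Conditions: (R)-TRIP (10 mol %), 7 (4 equiv), 4 Å MS, CH2Cl2 (0.03 M), −20 °C → rt
Reagents that add atoms: none
Why: The phosphoric acid dehydrates 6 to the hydrogen-bonded o-quinone methide 8; the unsubstituted alkene carbon of 7 attacks its methide carbon (C3–C4 bond) and the sulfur-stabilised cation is captured by the quinone-methide oxygen (O1–C2 bond), i.e. an asynchronous inverse-electron-demand oxa-[4+2] cycloaddition. The closest known reaction type is the chiral-phosphoric-acid-catalysed [4+2] cycloaddition of o-quinone methides generated in situ from o-hydroxybenzhydrols with vinyl sulfides, enamides or styrenes. The dihydropyran ring is the only ring closed, by intermolecular [4+2] union of the O1–C8a–C4a–C4 heterodiene with the two alkene carbons. C4 is set by the catalyst, which blocks one face of the bound o-quinone methide, whereas C2 should arise cis to the naphthyl group through endo orientation of sulfur and is inconsequential because step 4 re-sets it. The step needs regioselectivity, secured by the polarity match of the nucleophilic CH2 with the methide carbon, and chemoselectivity against Friedel–Crafts self-alkylation of the resorcinol ring, secured by excess 7 at high dilution. Because proton transfer between the two oxygens flanking C4a interconverts the two o-quinone methide geometries, either phenol can become O1 and the other is left as the 5-OH, so no protecting group and no regiochemical choice is needed.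

Step 4
Reactants: 9 (2S,4S)-4-(4,5-dimethoxynaphthalen-1-yl)-2-(phenylsulfanyl)-3,4-dihydro-2H-1-benzopyran-5-ol
Product: 11 Cladonaphchrom A [(2R,4S)-4-(4,5-dimethoxynaphthalen-1-yl)-2-methyl-3,4-dihydro-2H-1-benzopyran-5-ol], via anomeric sulfone 10 (not isolated)
Conditions: mCPBA (2.2 equiv), CH2Cl2, −20 → 0 °C; then AlMe3 (8 equiv), −78 °C → rt; aq. Rochelle salt
Reagents that add atoms: trimethylaluminium, C[Al](C)C; meta-chloroperbenzoic acid, OOC(=O)c1cccc(Cl)c1 (its oxygen enters only the non-isolated sulfone 10)
Why: Chemoselective S-oxidation gives the anomeric sulfone 10, which AlMe3 should ionise to the chroman-2-ylium ion (anomeric sulfone displacement, C-glycosylation type) and methylate on the face opposite the C4 naphthyl group, held pseudoaxial by peri strain with the 5-oxygen substituent, so that C2 is set as R, trans to the untouched C4 centre.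

Compound list
1 | 1,8-dimethoxynaphthalene | COc1cccc2cccc(OC)c12 | starting material
2 | 4-bromo-1,8-dimethoxynaphthalene | COc1cccc2c(Br)ccc(OC)c12 | intermediate
3 | 2,6-dihydroxybenzaldehyde | O=Cc1c(O)cccc1O | starting material
4 | (4,5-dimethoxynaphthalen-1-yl)lithium | [Li]c1ccc(OC)c2c(OC)cccc12 | intermediate
5 | disodium 2-formylbenzene-1,3-bis(olate) | O=Cc1c([O-])cccc1[O-].[Na+].[Na+] | intermediate
6 | 2-[(4,5-dimethoxynaphthalen-1-yl)(hydroxy)methyl]benzene-1,3-diol (racemic) | COc1cccc2c(C(O)c3c(O)cccc3O)ccc(OC)c12 | intermediate
7 | phenyl vinyl sulfide | C=CSc1ccccc1 | starting material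
8 | (6E)-6-[(4,5-dimethoxynaphthalen-1-yl)methylidene]-5-hydroxycyclohexa-2,4-dien-1-one | COc1cccc2c(/C=C3/C(=O)C=CC=C3O)ccc(OC)c12 | intermediate
9 | (2S,4S)-4-(4,5-dimethoxynaphthalen-1-yl)-2-(phenylsulfanyl)-3,4-dihydro-2H-1-benzopyran-5-ol | COc1cccc2c([C@@H]3C[C@H](Sc5ccccc5)Oc4cccc(O)c43)ccc(OC)c12 | intermediate
10 | (2S,4S)-2-(benzenesulfonyl)-4-(4,5-dimethoxynaphthalen-1-yl)-3,4-dihydro-2H-1-benzopyran-5-ol | COc1cccc2c([C@@H]3C[C@H](S(=O)(=O)c5ccccc5)Oc4cccc(O)c43)ccc(OC)c12 | intermediate
11 | Cladonaphchrom A, (2R,4S)-4-(4,5-dimethoxynaphthalen-1-yl)-2-methyl-3,4-dihydro-2H-1-benzopyran-5-ol | COc1cccc2c([C@@H]3C[C@@H](C)Oc4cccc(O)c43)ccc(OC)c12 | target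

Total step count: 4. Longest linear sequence: 4 (1 → 2 → 6 → 9 → 11).

Steps most likely to fail

1. Step 3 (key step). The catalyst may discriminate the two faces of the o-quinone methide only poorly, because the dienophile offers no hydrogen-bond donor and the second phenol can compete for the catalyst. The o-quinone methide may also alkylate the electron-rich resorcinol ring of a second molecule instead of undergoing cycloaddition. Fallback: setting out from 6, the cycloaddition with 7 is run without asymmetric induction (diphenyl phosphate, 5 mol %, slow addition of 6 to excess 7 at high dilution). This should give 9 together with its mirror image, the (2R,4R)-enantiomer of 9 F1, as the racemate. The two are separated by preparative SFC on a chiral polysaccharide phase, and the route is rejoined at 9.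

2. Step 4. Methyl delivery may occur on the wrong face and give the 2,4-cis epimer. The oxocarbenium ion may lose a C3 proton to give the 4H-chromene, or be intercepted by the activated peri carbon (C8) of the naphthyl group. The peracid may attack the electron-rich rings. Fallback: setting out from 9, silver-assisted hydrolysis of the S,O-acetal (AgNO3, 2,6-lutidine, THF/H2O) should give the lactol (4S)-4-(4,5-dimethoxynaphthalen-1-yl)-3,4-dihydro-2H-1-benzopyran-2,5-diol F2. Wittig methylenation of its open hydroxy-aldehyde form (Ph3P=CH2 in excess, THF) should give 2-[(1S)-1-(4,5-dimethoxynaphthalen-1-yl)but-3-en-1-yl]benzene-1,3-diol F3. Silver(I) triflate-catalysed Markovnikov hydroalkoxylation of the terminal alkene by either of the two equivalent phenols (AgOTf, DCE, 60 °C) then recloses the pyran ring without a free cation at C2. A chair-like transition state with methyl equatorial and naphthyl pseudoaxial should favour the trans product, and the route is rejoined at 11.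

3. Step 2. Addition to the electron-rich, poorly soluble bis-phenoxide aldehyde may be sluggish, and 6 may ionise and oligomerise during work-up. Fallback: setting out from 3, O-allylation (allyl bromide, K2CO3, DMF) should give 2,6-bis(prop-2-en-1-yloxy)benzaldehyde F4. Addition of aryllithium 4 (from 2, n-BuLi, THF, −78 °C) should give [2,6-bis(prop-2-en-1-yloxy)phenyl](4,5-dimethoxynaphthalen-1-yl)methanol F5. Deallylation under neutral conditions (Pd(PPh3)4, morpholine, THF) rejoins the route at 6.

Further compounds
F1 | step 3 | (2R,4R)-4-(4,5-dimethoxynaphthalen-1-yl)-2-(phenylsulfanyl)-3,4-dihydro-2H-1-benzopyran-5-ol (enantiomer of 9) | COc1cccc2c([C@H]3C[C@@H](Sc5ccccc5)Oc4cccc(O)c43)ccc(OC)c12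
F2 | step 4 | (4S)-4-(4,5-dimethoxynaphthalen-1-yl)-3,4-dihydro-2H-1-benzopyran-2,5-diol (anomeric mixture) | COc1cccc2c([C@@H]3CC(O)Oc4cccc(O)c43)ccc(OC)c12
F3 | step 4 | 2-[(1S)-1-(4,5-dimethoxynaphthalen-1-yl)but-3-en-1-yl]benzene-1,3-diol | COc1cccc2c([C@H](CC=C)c3c(O)cccc3O)ccc(OC)c12
F4 | step 2 | 2,6-bis(prop-2-en-1-yloxy)benzaldehyde | O=Cc1c(OCC=C)cccc1OCC=C
F5 | step 2 | [2,6-bis(prop-2-en-1-yloxy)phenyl](4,5-dimethoxynaphthalen-1-yl)methanol | COc1cccc2c(C(O)c3c(OCC=C)cccc3OCC=C)ccc(OC)c12
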